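Start with the easy step: each E that joins Z binds one Q, and each E lost to L binds none. Here is the flask.

Q 12 mM; E 3.00 equiv; time 8.0 h

    Q ⇌ Z, rate k1*(cs1 - [Z]) while solid is left; crystals form when [Z] > cs1 (cs1 = 3.0 mM, k1 = 0.059 min⁻¹)
    Z + E → Z.E (k2 = 2.0 M⁻¹ min⁻¹)
    Z + Z.E → Z.Z.E (k3 = 2.3 M⁻¹ min⁻¹)
    D ⇌ Z.E, rate k4*(cs4 - [Z.E]) while solid is left; crystals form when [Z.E] > cs4 (cs4 = 5.8 mM, k4 = 1.6 min⁻¹)
    E → L (k5 = 0.019 min⁻¹)

- how much Z.E and D together there is at 8.0 h, in percent of the Q charged
- concentration of Z in solution at 8.0 h, in percent of saturation

Two numbers seem to quarrel. With E as charged, Z has a half-life of 0.16 h against capture, shorter than the 0.61 h that E has against step 5, so capture looks like the winner. But these clocks belong to different molecules: Z meets plenty of E, while E meets little Z.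

So count dissolved Z as a fraction of the Q charge. On my first pass, inflow by step 1 against capture by E as charged puts Z at 11.3%. That Z gives E a total loss constant of 0.0217 min⁻¹. Now go round again: E met on average is half its charge, and Z starts from nothing, so I add that constant to the outflow and get 12.6%. At this Z, 13.8% of E goes to Z.E. Multiplied by 3.00 equiv, that makes 41.3% of the Q charge, the captured fraction: what E binds before L takes the rest.

Each captured Q takes one more Z into Z.Z.E, so once the solid has dissolved, the leftover Z is the charge less twice the captured fraction: 17.4%. That is less than the 25.0% of the charge that saturation holds, so the solution has room for it, and I count the solid as gone by 8.0 h. With Z held near that, Z.E decays pseudo-first-order at 0.288 h⁻¹, which gives me 4.12% for y and 86.1% for sat.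

The forecast differs from my reckoning: 10% and 28%, with “Z and Z.E consume each other nearly one-to-one”.

The simulation gives 3.49% and 80.1%.

The neighbour flask is this one read at 2.00 h: Z.E plus the pairs in Z.Z.E count 37.5% captured with 6.6% of E unbound, and the captured fraction scaled to the E used gives 38.6%. This flask at 8.00 h has not come to rest: E is at 0%, but Z.E still holds 3.49%, beside Z.Z.E at 76.5% and Z at 20.0%. The leftover Z I reckoned was 17.4%; at 80.0 h Z.E stands at 0%, Z.Z.E at 83.5% and Z at 16.5%.

The numbers of this flask are made up; the result is computed.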